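## Retrosynthetic overview

1. Ring B (the cyclohexenone) is numbered C1 = C=O, C2 = CH, C3 = C–OMe, C4 = ketal carbon, C5 = CH2, C6 = CH(allyl); ring A is the arene. The C6–H bond is traced back to a C6–S(O)-p-tolyl bond. The sulfoxide is a traceless activating and stereocontrolling group.
2. The sulfinyl ketone is disconnected into three components joined in one flask: a racemic squarate-derived cyclobutenone ketal, lithiated p-tolyl vinyl sulfoxide and allyl bromide. Bonds C1–C6, C4–C5 and C6–allyl are made and the old four-ring bond C1–C4 is broken.
3. Enabling feature: in ring B the ketal carbon C4 is γ to the C1 carbonyl through the C2=C3 enol ether, and the C5 methylene is β to the same carbonyl through C6. C4 and C5 are therefore the two ends of a 3-oxido-hexatriene C4=C3–C2=C1(O–)–C6=C5, whose C1–C4-bonded valence isomer is a cyclobutenolate.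
4. The cyclobutenone ketal comes from dimethyl squarate (mono-reduction) and 2-allyl-4,5-dimethoxyphenol (C4–OAr bond made with allylic transposition). The phenol comes from 3,4-dimethoxyphenol by O-allylation and Claisen rearrangement.
5. Ring order: ring A and the four-membered ring are bought. Ring B is formed in the penultimate step by C4–C5 closure at the expense of the four-membered ring.

Key step: step 6

Assumption: the target SMILES is read as (4R,6S), which places the C4 aryloxy group and the C6 allyl group on the same face of ring B; the route is planned for this isomer.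

## Route

Step 1
Reactants: 1 3,4-dimethoxyphenol; 2 allyl bromide
Product: 3 4-(allyloxy)-1,2-dimethoxybenzene
Conditions: K2CO3, acetone, reflux
Reagents that add atoms: none
Why: Williamson ether synthesis of a phenoxide with a reactive allylic halide, with no competing functional group present.

Step 2
Reactants: 3 4-(allyloxy)-1,2-dimethoxybenzene
Product: 4 2-allyl-4,5-dimethoxyphenol
Conditions: N,N-diethylaniline, 190 °C
Reagents that add atoms: none
Why: Aromatic Claisen rearrangement, in which the [3,3] shift should go to the free ortho position remote from the methoxy groups rather than to the position flanked by OMe, and tautomerisation restores the phenol.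

Step 3
Reactants: 5 dimethyl squarate
Product: 6 4-hydroxy-2,3-dimethoxycyclobut-2-en-1-one (racemic)
Conditions: LiAlH(Ot-Bu)3, THF, –78 to –20 °C; then H2O
Reagents that add atoms: none
Why: 1,2-mono-reduction of one of two equivalent carbonyl groups by a bulky, mild hydride, the reaction type used to enter semisquarate chemistry; the aluminium alkoxide formed resists a second reduction.

Step 4
Reactants: 6 4-hydroxy-2,3-dimethoxycyclobut-2-en-1-one; 4 2-allyl-4,5-dimethoxyphenol
Product: 8 4-(2-allyl-4,5-dimethoxyphenoxy)-3,4-dimethoxycyclobut-2-en-1-one (racemic), via trifluoroacetate 7 (not isolated)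
Conditions: (CF3CO)2O, 2,6-di-tert-butyl-4-methylpyridine, CH2Cl2, –78 °C; then 4, –78 to 0 °C
Reagents that add atoms: none
Why: Monoketal synthesis from an activated 4-hydroxycyclobutenone (SN1′-type displacement), in which the phenol oxygen replaces the allylic trifluoroacetate at the methoxy-bearing ring carbon because that terminus is oxygen-stabilised and the product gains the conjugated 3-methoxyenone; no stereocontrol is needed since step 6 erases this centre.

Step 5
Reactants: 9 menthyl p-toluenesulfinate
Product: 10 p-tolyl vinyl sulfoxide
Conditions: CH2=CHMgBr, THF–toluene, –20 to 0 °C; then H2O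
Reagents that add atoms: vinylmagnesium bromide, C=C[Mg]Br
Why: Andersen sulfoxide synthesis, a substitution at sulfur with clean inversion that carries the configuration of the crystalline sulfinate (equally available as either enantiomer) into the sulfoxide.

Step 6
Reactants: 10 p-tolyl vinyl sulfoxide (the antipode that gives 4R,6S); 8 4-(2-allyl-4,5-dimethoxyphenoxy)-3,4-dimethoxycyclobut-2-en-1-one; 2 allyl bromide
Product: 15 (4R,6S)-6-allyl-4-(2-allyl-4,5-dimethoxyphenoxy)-3,4-dimethoxy-6-(p-tolylsulfinyl)cyclohex-2-en-1-one, via lithiated sulfoxide 11 (not isolated), via cyclobutenolate 12 (not isolated), via oxidotriene 13 (not isolated), via sulfinyl enolate 14 (not isolated)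
Conditions: 10, LiN(i-Pr)2, THF, –78 °C; add 8, –78 °C, then warm to 0 °C; then 2, DMPU, –20 to 0 °C; work-up and chromatography below 20 °C
Reagents that add atoms: none
Why: Proposed new method: Lithiated sulfoxide 11 adds 1,2 to the single carbonyl of racemic 8 anti to the bulky aryloxy group (the face to which the ketal methoxy oxygen also guides lithium), so both enantiomers of 8 give cyclobutenolates 12 with O–Li cis to OAr, and oxyanion-accelerated conrotatory 4π opening with the oxido group turning outward erases both ring stereocentres and funnels them into one oxidotriene 13 (C3 and C6 cis on C1=C2, OAr inside and OMe outside on C4). 13 is a 2-acceptor-3-donor hexatriene and closes ring B by a thermally allowed disrotatory 6π electrocyclisation, equivalent to a 6-endo-trig vinylogous Michael addition of the ketene-acetal carbon C4 to the CH2 terminus C5 of the α-sulfinyl enone, which makes the C4–C5 bond and the stabilised enolate 14; allyl bromide then alkylates 14 at C6. The closest known reaction type is the ring expansion of cyclobutenones to cyclohexenones by addition of α-lithiated vinyl sulfones followed by the same 4π/6π sequence, and the facial model is that of metal-chelated α-sulfinyl enones in conjugate additions; new are the ketal-bearing triene terminus, the sulfoxide as source of absolute configuration and the allylation in the same flask. C4 is controlled by the sulfur stereocentre: lithium bridges the C1 oxido and the sulfinyl oxygen, which locks the s-cis C1–C6 conformer needed for closure and holds p-tolyl over one face of C5=C6, so C4 bonds to the other face, and with OAr inside this helical sense rotates OAr towards the tolyl side and OMe away from it, which is 4R for the appropriate sulfoxide enantiomer. C6 is alkylated anti to both p-tolyl and OAr (6S as drawn), but this centre is only provisional because step 7 resets it. The step needs face-selective addition to 8 (secured by the size difference between OAr and OMe), outward rotation of the oxido group (secured electronically), one helical sense (secured by the chelated sulfoxide) and C- over O-allylation (secured by the soft, doubly stabilised enolate), and since C4 epimers of 15 are diastereomers any minor isomer can be removed by chromatography before the auxiliary is cleaved.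

Step 7
Reactants: 15 (4R,6S)-6-allyl-4-(2-allyl-4,5-dimethoxyphenoxy)-3,4-dimethoxy-6-(p-tolylsulfinyl)cyclohex-2-en-1-one
Product: 17 (4R,6S)-6-allyl-4-(2-allyl-4,5-dimethoxyphenoxy)-3,4-dimethoxycyclohex-2-en-1-one, via magnesium enolate 16 (not isolated)
Conditions: i-PrMgCl, THF, –78 °C; then 2,6-di-tert-butyl-4-methylphenol, –78 °C; pH 7 buffer
Reagents that add atoms: none
Why: Sulfoxide–magnesium exchange at sulfur expels the best carbanion leaving group as the cross-conjugated enolate 16 without touching C4, and kinetic protonation by the bulky phenol from the face opposite the C4 aryloxy group should place H anti and the allyl group syn to OAr (6S).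

## Compound list

1 | 3,4-dimethoxyphenol | COc1ccc(O)cc1OC | starting material
2 | allyl bromide | C=CCBr | starting material
3 | 4-(allyloxy)-1,2-dimethoxybenzene | C=CCOc1ccc(OC)c(OC)c1 | intermediate
4 | 2-allyl-4,5-dimethoxyphenol | C=CCc1cc(OC)c(OC)cc1O | intermediate
5 | dimethyl squarate (3,4-dimethoxycyclobut-3-ene-1,2-dione) | COC1=C(OC)C(=O)C1=O | starting material
6 | 4-hydroxy-2,3-dimethoxycyclobut-2-en-1-one, racemic | COC1=C(OC)C(O)C1=O | intermediate
7 | 2,3-dimethoxy-4-oxocyclobut-2-en-1-yl trifluoroacetate, racemic, not isolated | COC1=C(OC)C(OC(=O)C(F)(F)F)C1=O | intermediate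
8 | 4-(2-allyl-4,5-dimethoxyphenoxy)-3,4-dimethoxycyclobut-2-en-1-one, racemic | COC1=CC(=O)C1(OC)Oc1cc(OC)c(OC)cc1CC=C | intermediate
9 | menthyl p-toluenesulfinate, one enantiomer of the crystalline diastereomer | CC(C)C1CCC(C)CC1OS(=O)c2ccc(C)cc2 | starting material
10 | p-tolyl vinyl sulfoxide, one enantiomer; structures 9–15 do not show the hand of the auxiliary | C=CS(=O)c1ccc(C)cc1 | intermediate
11 | 1-lithiovinyl p-tolyl sulfoxide, sulfur arrangement as in 10, not isolated | [Li]C(=C)S(=O)c1ccc(C)cc1 | intermediate
12 | lithium 4-aryloxy-3,4-dimethoxy-1-[1-(p-tolylsulfinyl)vinyl]cyclobut-2-en-1-olate, O–Li cis to OAr; the adduct of one enantiomer of 8 is drawn, the adduct of the other has both ring centres inverted; not isolated | [Li]O[C@@]1(C(=C)S(=O)c2ccc(C)cc2)C=C(OC)[C@@]1(OC)Oc2cc(OC)c(OC)cc2CC=C | intermediate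
13 | lithium 6-aryloxy-5,6-dimethoxy-2-(p-tolylsulfinyl)hexa-1,3,5-trien-3-olate, chain carbons cis on the central double bond, aryloxy inside; not isolated | C=C(S(=O)c1ccc(C)cc1)/C(O[Li])=C\C(OC)=C(OC)/Oc1cc(OC)c(OC)cc1CC=C | intermediate
14 | lithium (4R)-4-aryloxy-3,4-dimethoxy-6-(p-tolylsulfinyl)cyclohexa-1(6),2-dien-1-olate, not isolated | [Li]OC1=C(S(=O)c2ccc(C)cc2)C[C@@](OC)(Oc2cc(OC)c(OC)cc2CC=C)C(OC)=C1 | intermediate
15 | (4R,6S)-6-allyl-4-(2-allyl-4,5-dimethoxyphenoxy)-3,4-dimethoxy-6-(p-tolylsulfinyl)cyclohex-2-en-1-one; sulfur arrangement as in 10; allyl anti and sulfinyl syn to OAr | C=CCc1cc(OC)c(OC)cc1O[C@]1(OC)C[C@](CC=C)(S(=O)c2ccc(C)cc2)C(=O)C=C1OC | intermediate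
16 | chloromagnesium (4R)-6-allyl-4-aryloxy-3,4-dimethoxycyclohexa-1(6),2-dien-1-olate, not isolated | Cl[Mg]OC1=C(CC=C)C[C@@](OC)(Oc2cc(OC)c(OC)cc2CC=C)C(OC)=C1 | intermediate
17 | (4R,6S)-6-allyl-4-(2-allyl-4,5-dimethoxyphenoxy)-3,4-dimethoxycyclohex-2-en-1-one | C=CCc1cc(OC)c(OC)cc1O[C@]1(OC)C[C@H](CC=C)C(=O)C=C1OC | target

## Step count and risks

Total step count: 7. Longest linear sequence: 5 steps (steps 1, 2, 4, 6, 7).

Steps most likely to fail:

1. **Step 6.**
   - Risk: the C4 selectivity may erode, either because the lithiated sulfoxide adds to both faces of 8 (two triene geometries, which close to opposite C4 configurations) or because the chelated sulfoxide biases the helical sense of closure only weakly. Thermal syn-elimination of the sulfoxide from 15 is a further loss channel.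
   - Fallback (known chemistry, sets out from 8, returns at 17): the cascade is run in its established achiral form with phenyl vinyl sulfone, LiN(i-Pr)2 (THF, –78 to 0 °C) and allyl bromide to give racemic 6-allyl-6-(phenylsulfonyl)cyclohexenone F1. Al/Hg amalgam in aqueous THF removes the sulfonyl group. The racemic cis ketone, that is 17 together with its mirror image (4S,6R)-ketone F2, is then resolved by preparative chromatography on a chiral stationary phase.

2. **Step 4.**
   - Risk: ring carbon alkylation of the electron-rich phenol, attack at the carbinol carbon instead of the methoxy-bearing carbon, or reversal of the mixed ketal under the acid set free.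
   - Fallback (sets out from 6 and 4, returns at 8): trifluoroacetate 7 is quenched with methanol instead of the phenol to give the standard monoketal 3,4,4-trimethoxycyclobut-2-en-1-one F3. Phenol 4 is silylated (Me3SiCl, Et3N) to (2-allyl-4,5-dimethoxyphenoxy)trimethylsilane F4. Catalytic Me3SiOTf in CH2Cl2 at –78 °C then exchanges one ketal methoxy group for the aryloxy group under non-protic conditions.

3. **Step 7.**
   - Risk: poor facial selectivity in the protonation of enolate 16, or epimerisation at C6 during work-up.
   - Fallback (sets out from 15, returns at 17): C6 is set under thermodynamic instead of kinetic control. Enolate 16 is quenched unselectively (aqueous NH4Cl), and the mixture containing the (4R,6R)-epimer F5 is equilibrated with catalytic DBU in toluene. 17 is separated and F5 recycled.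
   - The two modes are complementary. If OAr is pseudoaxial in 16, the kinetic proton enters anti to it and gives 17. If OMe is pseudoaxial instead, the same conformational preference makes 17, with allyl and OAr both pseudoequatorial, the more stable epimer.

Further compounds
F1 | step 6 | 6-allyl-4-(2-allyl-4,5-dimethoxyphenoxy)-3,4-dimethoxy-6-(phenylsulfonyl)cyclohex-2-en-1-one, racemic, one enantiomer drawn, allyl anti to OAr | C=CCc1cc(OC)c(OC)cc1O[C@]1(OC)C[C@](CC=C)(S(=O)(=O)c2ccccc2)C(=O)C=C1OC
F2 | step 6 | (4S,6R)-6-allyl-4-(2-allyl-4,5-dimethoxyphenoxy)-3,4-dimethoxycyclohex-2-en-1-one, mirror image of 17 | C=CCc1cc(OC)c(OC)cc1O[C@@]1(OC)C[C@@H](CC=C)C(=O)C=C1OC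
F3 | step 4 | 3,4,4-trimethoxycyclobut-2-en-1-one | COC1=CC(=O)C1(OC)OC
F4 | step 4 | (2-allyl-4,5-dimethoxyphenoxy)trimethylsilane | C=CCc1cc(OC)c(OC)cc1O[Si](C)(C)C
F5 | step 7 | (4R,6R)-6-allyl-4-(2-allyl-4,5-dimethoxyphenoxy)-3,4-dimethoxycyclohex-2-en-1-one | C=CCc1cc(OC)c(OC)cc1O[C@]1(OC)C[C@@H](CC=C)C(=O)C=C1OC
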